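In a closed flask of constant volume the first nucleophile keeps its count, free plus bound equal to its charge of 0.0950 M, so if each target holds one of them, target draws on a fixed purse while the substrate charge varies from flask to flask.

| flask | substrate | first nucleophile | second nucleophile | remark | time |
|---|---|---|---|---|---|
| east | 0.12 M | 0.095 M | 0.15 M | run made earlier |  |
| south | 0.58 M | 0.095 M | 0.15 M | run made earlier |  |
| elm | 0.10 M | 0.0950 M | 0.150 M |  | 2.5 d |
| cedar | 0.15 M | 0.0950 M | 0.150 M |  | 2.5 d |
| maple | 0.25 M | 0.0950 M | 0.150 M |  | 2.5 d |
| larch | 0.30 M | 0.0950 M | 0.150 M |  | 2.5 d |
| birch | 0.50 M | 0.0950 M | 0.150 M |  | 2.5 d |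

| run | time / h | target / % |
|---|---|---|
| east | 3.00 | 2.0 |
| east | 6.00 | 4.0 |
| east | 12.0 | 7.7 |
| east | 20.0 | 11.4 |
| east | 40.0 | 17.0 |
| south | 8.00 | 3.6 |
| south | 15.0 | 6.2 |
| south | 25.0 | 5.7 |
| south | 30.0 | 5.4 |
| south | 40.0 | 5.2 |

(readings scatter by 0.5 percentage points)

- the earlier runs were read with a standard deviation of 0.5 percentage points
- "hardly changes" means that all values lie within two and a half points (for a concentration: within two and a half percent of the largest)

- [target] at the end for elm, cedar, maple, larch, birch, in this order
- the shape of the row from first to last (falls all the way / falls, then rises / rises, then falls / hardly changes / rises all the way)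

The bench rule reads the start of the east run, where target reaches 4.0% of the substrate charged after 6.00 h, which gives a yield rate s of 0.00667 /h; taken as pseudo-first-order in substrate, target then forms at s[substrate] in proportion to the charge. The nucleophile clock is the charge of first nucleophile divided by that early rate, the time the purse lasts if target formation spends it at that pace, and for the south charge it reads 24.6 h. The clock shortens as the substrate charge grows, from 3.96 d for cedar to 2.38 d for maple, and the asked time of 2.5 d lies between them, so at the early pace, as an estimate and no more, target formation would spend the purse within the run from about maple upward.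

The border of the rule shows in the east run, where the reading at 40.0 h is 17.0% against 26.7% from the early rate, a ratio of 0.637. The pace slackens, so the real clock runs longer than printed, and the top of the row should stand at maple or just above it. South adds that target can also fall, from 6.2% at 15.0 h to 5.2% at 40.0 h, so the row should drop past its top.

The forecast gives 0.021 M, 0.029 M, 0.037 M, 0.038 M and 0.032 M, a row that rises, then falls, on the ground that “a reagent seems to run out and the target is then slowly consumed”.

The flasks give 0.0223 M, 0.0282 M, 0.0334 M, 0.0336 M and 0.0227 M, a row that rises, then falls, as forecast, with birch ending lower than forecast.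

    intermediate → solvolysis product (k = 0.00470 /min)
    substrate → intermediate (k = 1.90 × 10⁻⁴ /min)
    substrate + target → side product (k = 0.00230 /M/min)
    second nucleophile + intermediate → other capture product (k = 0.250 /M/min)
    first nucleophile + intermediate → target (k = 0.820 /M/min)
    2 substrate → homo dimer (k = 1.10 × 10⁻⁵ /M/min)

In elm the clock of 5.94 d outlasts the 2.5 d, 69% of the first nucleophile still stands at the end, and at 1.01 d target is made 3.93 times faster than it is used up. In birch the clock of 1.19 d is shorter than the 2.5 d, and the end finds target at 4.54% of the substrate charged and the first nucleophile at 1.8% of its charge.

The numbers in the tables come from a simulation for substances that don't exist.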